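**Retrosynthetic overview**

1. Feature: ring A is a 1,3,5-trioxygenated benzene (C1' acyl, C2'–OH, C4'–OH, C6'–OMe) in which C3', the carbon bonded to the diarylmethine C7, lies between the oxygenated carbons C2' and C4'. That is where the substituted carbon of a siloxyalkyne ends up in a cyclobutenone benzannulation.
2. Key disconnection: ring A → 3-methoxycyclobut-2-en-1-one + a siloxyalkyne carrying C7, ring C and the C1–C6 chain (bonds C2'–C3', C4'–C5', C1'–C2'). Ring A is the only ring made; rings B, C and the cinnamoyl ring come from 4-hydroxyphenyl starting materials.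
3. C7 comes from anti-SN2' alkynylation of a (5R,6Z)-allylic phosphate; C5 from asymmetric transfer hydrogenation of an ynone (Weinreb amide + arylacetylide); C3 from asymmetric hydrogenation of a β-keto ester.
4. After the annulation: silylation (C1' and C5' become equivalent), iodination, Stille acetylation, aldol condensation, global desilylation.

Key step: step 16

Remark: names keep the numbering of the target (chain C1 = CH2 on ring B, C3 = carbinol carbon, C7 = diarylmethine carbon; ring A = C1'–C6'). TBS = tert-butyldimethylsilyl, TIPS = triisopropylsilyl, R7 = the (3S,5E)-3-(TBSO)-1,7-bis[4-(TBSO)phenyl]hept-5-en-7-yl group with the C7 arrangement of the target. The CIP letter at C7 changes with the alkyne substituent (R in 19 and 23, S in 20) while the spatial arrangement stays the same. The facial sense of the two Noyori catalysts is assumed to follow the usual models.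

**Route**

Step 1
Reactants: 1 4-hydroxybenzaldehyde
Product: 2 4-(tert-butyldimethylsilyloxy)benzaldehyde
Conditions: TBSCl, imidazole, CH2Cl2, rt
Reagents that add atoms: tert-butyldimethylsilyl chloride, CC(C)(C)[Si](C)(C)Cl
Why: Imidazole-promoted O-silylation of the phenol masks the acidic OH for the organolithium steps that follow.

Step 2
Reactants: 2 4-(tert-butyldimethylsilyloxy)benzaldehyde
Product: 4 tert-butyl(4-ethynylphenoxy)dimethylsilane, via diazoalkene 3 (not isolated)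
Conditions: Me3SiCHN2, n-BuLi, THF, −78 °C → rt
Reagents that add atoms: (trimethylsilyl)diazomethane, C[Si](C)(C)C=[N+]=[N-]
Why: Colvin homologation, in which lithiated (trimethylsilyl)diazomethane adds to the aldehyde, Peterson-type loss of silanolate gives diazoalkene 3, and loss of N2 with 1,2-hydrogen shift gives the alkyne without the methanolic base that would cleave the aryl silyl ether.

Step 3
Reactants: 5 3-(4-hydroxyphenyl)propanoic acid
Product: 7 3-[4-(tert-butyldimethylsilyloxy)phenyl]propanoic acid, via silyl ester 6 (not isolated)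
Conditions: TBSCl (2.3 equiv), imidazole, DMF, rt; then AcOH/THF/H2O, rt
Reagents that add atoms: tert-butyldimethylsilyl chloride, CC(C)(C)[Si](C)(C)Cl
Why: Exhaustive silylation followed by selective hydrolysis of the much more labile silyl ester frees the acid and keeps the aryl silyl ether.

Step 4
Reactants: 7 3-[4-(tert-butyldimethylsilyloxy)phenyl]propanoic acid
Product: 9 ethyl 3-oxo-5-[4-(tert-butyldimethylsilyloxy)phenyl]pentanoate, via acyl Meldrum's acid 8 (not isolated)
Conditions: Meldrum's acid, DCC, DMAP, CH2Cl2, 0 °C → rt; then EtOH, reflux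
Reagents that add atoms: Meldrum's acid, CC1(C)OC(=O)CC(=O)O1; ethanol, CCO
Why: Carbodiimide-mediated C-acylation of Meldrum's acid followed by ethanolysis with loss of acetone and CO2 is a standard two-carbon homologation of an acid to a β-keto ester.

Step 5
Reactants: 9 ethyl 3-oxo-5-[4-(tert-butyldimethylsilyloxy)phenyl]pentanoate
Product: 10 ethyl (3S)-3-hydroxy-5-[4-(tert-butyldimethylsilyloxy)phenyl]pentanoate
Conditions: H2 (10 atm), RuCl2[(S)-BINAP] (1 mol %), EtOH, 50 °C
Reagents that add atoms: none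
Why: Noyori asymmetric hydrogenation of a β-keto ester, in which the ester-chelated Ru–(S)-BINAP hydride should add to one carbonyl face and give the (S)-carbinol (C3 of the target) under reagent control.

Step 6
Reactants: 10 ethyl (3S)-3-hydroxy-5-[4-(tert-butyldimethylsilyloxy)phenyl]pentanoate
Product: 11 ethyl (3S)-3-(tert-butyldimethylsilyloxy)-5-[4-(tert-butyldimethylsilyloxy)phenyl]pentanoate
Conditions: TBSCl, imidazole, DMF, rt
Reagents that add atoms: tert-butyldimethylsilyl chloride, CC(C)(C)[Si](C)(C)Cl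
Why: Routine silylation of the secondary alcohol keeps C3–O inert through the organometallic and thermal steps.

Step 7
Reactants: 11 ethyl (3S)-3-(tert-butyldimethylsilyloxy)-5-[4-(tert-butyldimethylsilyloxy)phenyl]pentanoate
Product: 12 (3S)-N-methoxy-N-methyl-3-(tert-butyldimethylsilyloxy)-5-[4-(tert-butyldimethylsilyloxy)phenyl]pentanamide
Conditions: MeNH(OMe)·HCl, i-PrMgCl, THF, −20 → 0 °C
Reagents that add atoms: N,O-dimethylhydroxylamine hydrochloride, CNOC.Cl
Why: Weinreb amide formation by aminolysis of the ester with the chloromagnesium amide at low temperature, which avoids β-elimination of the silyloxy group.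

Step 8
Reactants: 4 tert-butyl(4-ethynylphenoxy)dimethylsilane; 12 Weinreb amide
Product: 14 (3S)-3-(TBSO)-1,7-bis[4-(TBSO)phenyl]hept-6-yn-5-one, via lithium acetylide 13 (not isolated)
Conditions: 4, n-BuLi, THF, −78 °C; then 12, −78 → 0 °C
Reagents that add atoms: none
Why: Acylation of a lithium acetylide by a Weinreb amide stops at the ketone because the chelated tetrahedral adduct survives until work-up.

Step 9
Reactants: 14 (3S)-3-(TBSO)-1,7-bis[4-(TBSO)phenyl]hept-6-yn-5-one
Product: 15 (3S,5R)-3-(TBSO)-1,7-bis[4-(TBSO)phenyl]hept-6-yn-5-ol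
Conditions: Ru(p-cymene)[(R,R)-TsNCHPhCHPhNH] (2 mol %), i-PrOH, rt
Reagents that add atoms: none
Why: Noyori asymmetric transfer hydrogenation of an alkynyl ketone, in which the alkyne takes the place of the aryl group of an aryl alkyl ketone, so the (R,R)-catalyst should give the (5R)-alcohol under base-free conditions that spare the β-silyloxy ketone and override the remote C3 centre.

Step 10
Reactants: 15 (3S,5R)-3-(TBSO)-1,7-bis[4-(TBSO)phenyl]hept-6-yn-5-ol
Product: 16 (3S,5R,6Z)-3-(TBSO)-1,7-bis[4-(TBSO)phenyl]hept-6-en-5-ol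
Conditions: H2 (1 atm), Pd/CaCO3 poisoned with Pb(OAc)2 (Lindlar catalyst), quinoline, EtOAc, rt
Reagents that add atoms: none
Why: Lindlar semihydrogenation adds H2 syn and gives the (Z)-alkene, the geometry that enforces a single reactive conformer in step 12.

Step 11
Reactants: 16 (3S,5R,6Z)-3-(TBSO)-1,7-bis[4-(TBSO)phenyl]hept-6-en-5-ol
Product: 17 diethyl (3S,5R,6Z)-3-(TBSO)-1,7-bis[4-(TBSO)phenyl]hept-6-en-5-yl phosphate
Conditions: (EtO)2P(O)Cl, pyridine, DMAP (cat.), CH2Cl2, 0 °C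
Reagents that add atoms: diethyl chlorophosphate, CCOP(=O)(Cl)OCC
Why: O-phosphorylation of the secondary allylic alcohol with retention at C5 installs the leaving group for copper-catalysed allylic substitution.

Step 12
Reactants: 17 allylic phosphate; 18 ethynyltrimethylsilane
Product: 19 (3S,5E,7R)-3-(TBSO)-1,7-bis[4-(TBSO)phenyl]-7-[(trimethylsilyl)ethynyl]hept-5-ene
Conditions: CuCl (10 mol %), LiOt-Bu (2 equiv), 18 (2 equiv), THF, 25 °C
Reagents that add atoms: none
Why: Copper-catalysed γ-selective anti-SN2' coupling of a secondary (Z)-allylic phosphate with a terminal alkyne, in which the monovalent copper acetylide attacks C7 opposite to the phosphate in the conformer that holds C5–H in the alkene plane (allylic 1,3-strain with the cis aryl group), so that (5R) is transferred to (7R) and the new C5=C6 bond is E.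

Step 13
Reactants: 19 silylalkyne
Product: 20 (3S,5E,7S)-7-ethynyl-3-(TBSO)-1,7-bis[4-(TBSO)phenyl]hept-5-ene
Conditions: AgNO3 (10 mol %), acetone/H2O, rt
Reagents that add atoms: none
Why: Silver-catalysed protiodesilylation removes the alkynyl SiMe3 group through a silver acetylide and leaves the O-silyl ethers, which carbonate/methanol or fluoride would attack.

Step 14
Reactants: 20 terminal alkyne
Product: 23 (3S,5E,7R)-3-(TBSO)-1,7-bis[4-(TBSO)phenyl]-7-[(triisopropylsilyloxy)ethynyl]hept-5-ene, via lithium acetylide 21 (not isolated), via lithium ynolate 22 (not isolated)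
Conditions: n-BuLi (1.0 equiv), THF, −78 °C; LiOOt-Bu (from t-BuOOH and LiHMDS, THF, −78 °C), −78 → 0 °C; TIPSOTf, −78 → 0 °C
Reagents that add atoms: tert-butyl hydroperoxide, CC(C)(C)OO; triisopropylsilyl triflate, CC(C)[Si](C(C)C)(C(C)C)OS(=O)(=O)C(F)(F)F
Why: Oxidation of a lithium acetylide by electrophilic oxygen transfer from lithium tert-butyl peroxide gives the ynolate, which the bulky silyl triflate traps on oxygen, while one equivalent of n-BuLi at −78 °C should remove the sp C–H much faster than the C7–H.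

Step 15
Reactants: 24 cyclobutane-1,3-dione
Product: 25 3-methoxycyclobut-2-en-1-one
Conditions: Me3SiCHN2, MeOH/Et2O, 0 °C
Reagents that add atoms: (trimethylsilyl)diazomethane, C[Si](C)(C)C=[N+]=[N-]
Why: The dione reacts as its acidic enol (a vinylogous acid) and is O-methylated by the diazomethane equivalent formed from (trimethylsilyl)diazomethane and methanol.

Step 16
Reactants: 23 siloxyalkyne; 25 3-methoxycyclobut-2-en-1-one
Product: 30 2-(R7)-5-methoxy-3-(triisopropylsilyloxy)phenol, via vinylketene 26 (not isolated), via vinylcyclobutenone 27 (not isolated), via dienylketene 28 (not isolated), via cyclohexadienone 29 (not isolated)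
Conditions: toluene, 80 → 110 °C (sealed tube), slow addition of 25 (1.5 equiv)
Reagents that add atoms: none
Why: Heating opens 25 by four-electron electrocyclic ring opening to vinylketene 26, whose ketene carbon is attacked by the carbon of 23 that carries C7 (the nucleophilic carbon β to the siloxy oxygen) to give the [2+2] adduct 27 with the new bonds C2'–C3' and C4'–C5'; 27 opens again to dienylketene 28, which closes ring A by six-electron electrocyclisation (C1'–C2') to dienone 29 and tautomerises to phenol 30. The closest known reaction is the Danheiser benzannulation of cyclobutenones with siloxyalkynes to 2-substituted resorcinol monosilyl ethers, here run with a 3-alkoxycyclobutenone. Ring A is therefore closed by a pericyclic closure and not by substitution at the crowded C3'–C7 junction. No stereocentre is created (the sp3 ring carbon of 27 is lost on ring opening), and C7 is neither ionised nor deprotonated in this neutral thermal cascade, so it should keep its configuration. The selectivity needed is the regiochemistry of the ketene–alkyne union, which the polarisation of the siloxyalkyne secures: C7 is placed at C3' between the carbon from the ketene carbonyl (C2'–OH) and the siloxy carbon (C4'–OTIPS), with the methoxy carbon at C6'. Slow addition of 25 keeps the ketene concentration low so that the hindered phenol of 30 is not O-acylated.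

Step 17
Reactants: 30 phenol
Product: 31 (3S,5E,7R)-7-[4-methoxy-2,6-bis(triisopropylsilyloxy)phenyl]-3-(TBSO)-1,7-bis[4-(TBSO)phenyl]hept-5-ene
Conditions: TIPSOTf, 2,6-lutidine, CH2Cl2, 0 °C
Reagents that add atoms: triisopropylsilyl triflate, CC(C)[Si](C(C)C)(C(C)C)OS(=O)(=O)C(F)(F)F
Why: Silylation of the remaining phenol with the silyl triflate makes the two ring A oxygens identical, so C1' and C5' become equivalent, and masks the OH for the enolate chemistry.

Step 18
Reactants: 31 bis-TIPS ether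
Product: 32 (3S,5E,7R)-7-[3-iodo-4-methoxy-2,6-bis(triisopropylsilyloxy)phenyl]-3-(TBSO)-1,7-bis[4-(TBSO)phenyl]hept-5-ene
Conditions: NIS (1.05 equiv), CH2Cl2, −20 → 0 °C, dark
Reagents that add atoms: N-iodosuccinimide, O=C1CCC(=O)N1I
Why: Electrophilic aromatic iodination needs no acid on the tri-oxygenated ring A, which is far more nucleophilic than rings B and C or the alkene, and one equivalent of NIS should stop at mono-iodination of one of the two equivalent CH positions.

Step 19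
Reactants: 32 aryl iodide
Product: 34 1-[3-(R7)-6-methoxy-2,4-bis(triisopropylsilyloxy)phenyl]ethan-1-one, via enol ether 33 (not isolated)
Conditions: Bu3SnC(OEt)=CH2, Pd2(dba)3 (5 mol %), AsPh3, CuI (cat.), DMF, 70 °C; then 1 M HCl, THF, 0 °C
Reagents that add atoms: tributyl(1-ethoxyvinyl)stannane, CCCC[Sn](CCCC)(CCCC)C(=C)OCC; water, O
Why: Stille coupling with the α-ethoxyvinylstannane (an acetyl anion equivalent) and brief dilute-acid hydrolysis of the enol ether install the acetyl group without Friedel–Crafts acid, which could cleave the C3'–C7 bond by ipso protonation.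

Step 20
Reactants: 34 aryl methyl ketone; 2 4-(tert-butyldimethylsilyloxy)benzaldehyde
Product: 38 (E)-1-[3-(R7)-6-methoxy-2,4-bis(triisopropylsilyloxy)phenyl]-3-[4-(tert-butyldimethylsilyloxy)phenyl]prop-2-en-1-one, via lithium enolate 35 (not isolated), via lithium aldolate 36 (not isolated), via mesylate 37 (not isolated)
Conditions: LiHMDS, THF, −78 °C; 2, −78 °C; then MsCl, Et3N, −78 °C → rt
Reagents that add atoms: none
Why: Directed aldol addition of the lithium enolate to the non-enolisable aldehyde, then mesylation of the aldolate and E1cB elimination, should give the (E)-enone under aprotic conditions that keep the aryl silyl ethers, which a hydroxide-mediated Claisen–Schmidt condensation would not.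

Step 21
Reactants: 38 hexasilyl ether
Product: 39 epicalyxin B
Conditions: TBAF, AcOH, THF, 0 °C → rt
Reagents that add atoms: none
Why: Fluoride-mediated desilylation cleaves all six Si–O bonds, and the acetic acid buffer keeps the phenoxides from cyclising the 2'-hydroxychalcone to a flavanone and keeps C7 away from strong acid or base.

**Compound list**

1 | 4-hydroxybenzaldehyde | O=Cc1ccc(O)cc1 | starting material
2 | 4-(tert-butyldimethylsilyloxy)benzaldehyde | O=Cc1ccc(O[Si](C)(C)C(C)(C)C)cc1 | intermediate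
3 | 1-(2-diazoethenyl)-4-(tert-butyldimethylsilyloxy)benzene (not isolated) | [N-]=[N+]=C=Cc1ccc(O[Si](C)(C)C(C)(C)C)cc1 | intermediate
4 | tert-butyl(4-ethynylphenoxy)dimethylsilane | C#Cc1ccc(O[Si](C)(C)C(C)(C)C)cc1 | intermediate
5 | 3-(4-hydroxyphenyl)propanoic acid | OC(=O)CCc1ccc(O)cc1 | starting material
6 | tert-butyldimethylsilyl 3-[4-(tert-butyldimethylsilyloxy)phenyl]propanoate (not isolated) | CC(C)(C)[Si](C)(C)OC(=O)CCc1ccc(O[Si](C)(C)C(C)(C)C)cc1 | intermediate
7 | 3-[4-(tert-butyldimethylsilyloxy)phenyl]propanoic acid | OC(=O)CCc1ccc(O[Si](C)(C)C(C)(C)C)cc1 | intermediate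
8 | 2,2-dimethyl-5-{3-[4-(tert-butyldimethylsilyloxy)phenyl]propanoyl}-1,3-dioxane-4,6-dione (not isolated) | CC1(C)OC(=O)C(C(=O)CCc2ccc(O[Si](C)(C)C(C)(C)C)cc2)C(=O)O1 | intermediate
9 | ethyl 3-oxo-5-[4-(tert-butyldimethylsilyloxy)phenyl]pentanoate | CCOC(=O)CC(=O)CCc1ccc(O[Si](C)(C)C(C)(C)C)cc1 | intermediate
10 | ethyl (3S)-3-hydroxy-5-[4-(tert-butyldimethylsilyloxy)phenyl]pentanoate | CCOC(=O)C[C@@H](O)CCc1ccc(O[Si](C)(C)C(C)(C)C)cc1 | intermediate
11 | ethyl (3S)-3-(tert-butyldimethylsilyloxy)-5-[4-(tert-butyldimethylsilyloxy)phenyl]pentanoate | CCOC(=O)C[C@@H](O[Si](C)(C)C(C)(C)C)CCc1ccc(O[Si](C)(C)C(C)(C)C)cc1 | intermediate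
12 | (3S)-N-methoxy-N-methyl-3-(tert-butyldimethylsilyloxy)-5-[4-(tert-butyldimethylsilyloxy)phenyl]pentanamide | CON(C)C(=O)C[C@@H](O[Si](C)(C)C(C)(C)C)CCc1ccc(O[Si](C)(C)C(C)(C)C)cc1 | intermediate
13 | lithium [4-(tert-butyldimethylsilyloxy)phenyl]acetylide (not isolated) | [Li]C#Cc1ccc(O[Si](C)(C)C(C)(C)C)cc1 | intermediate
14 | (3S)-3-(TBSO)-1,7-bis[4-(TBSO)phenyl]hept-6-yn-5-one | O=C(C#Cc1ccc(O[Si](C)(C)C(C)(C)C)cc1)C[C@@H](O[Si](C)(C)C(C)(C)C)CCc1ccc(O[Si](C)(C)C(C)(C)C)cc1 | intermediate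
15 | (3S,5R)-3-(TBSO)-1,7-bis[4-(TBSO)phenyl]hept-6-yn-5-ol | O[C@@H](C#Cc1ccc(O[Si](C)(C)C(C)(C)C)cc1)C[C@@H](O[Si](C)(C)C(C)(C)C)CCc1ccc(O[Si](C)(C)C(C)(C)C)cc1 | intermediate
16 | (3S,5R,6Z)-3-(TBSO)-1,7-bis[4-(TBSO)phenyl]hept-6-en-5-ol | O[C@@H](/C=C\c1ccc(O[Si](C)(C)C(C)(C)C)cc1)C[C@@H](O[Si](C)(C)C(C)(C)C)CCc1ccc(O[Si](C)(C)C(C)(C)C)cc1 | intermediate
17 | diethyl (3S,5R,6Z)-3-(TBSO)-1,7-bis[4-(TBSO)phenyl]hept-6-en-5-yl phosphate | CCOP(=O)(OCC)O[C@@H](/C=C\c1ccc(O[Si](C)(C)C(C)(C)C)cc1)C[C@@H](O[Si](C)(C)C(C)(C)C)CCc1ccc(O[Si](C)(C)C(C)(C)C)cc1 | intermediate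
18 | ethynyltrimethylsilane | C#C[Si](C)(C)C | starting material
19 | (3S,5E,7R)-3-(TBSO)-1,7-bis[4-(TBSO)phenyl]-7-[(trimethylsilyl)ethynyl]hept-5-ene | C[Si](C)(C)C#C[C@H](/C=C/C[C@@H](O[Si](C)(C)C(C)(C)C)CCc1ccc(O[Si](C)(C)C(C)(C)C)cc1)c1ccc(O[Si](C)(C)C(C)(C)C)cc1 | intermediate
20 | (3S,5E,7S)-7-ethynyl-3-(TBSO)-1,7-bis[4-(TBSO)phenyl]hept-5-ene | C#C[C@H](/C=C/C[C@@H](O[Si](C)(C)C(C)(C)C)CCc1ccc(O[Si](C)(C)C(C)(C)C)cc1)c1ccc(O[Si](C)(C)C(C)(C)C)cc1 | intermediate
21 | lithium acetylide of 20 (not isolated) | [Li]C#C[C@H](/C=C/C[C@@H](O[Si](C)(C)C(C)(C)C)CCc1ccc(O[Si](C)(C)C(C)(C)C)cc1)c1ccc(O[Si](C)(C)C(C)(C)C)cc1 | intermediate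
22 | lithium ynolate R7–C≡C–OLi (not isolated) | [Li]OC#C[C@H](/C=C/C[C@@H](O[Si](C)(C)C(C)(C)C)CCc1ccc(O[Si](C)(C)C(C)(C)C)cc1)c1ccc(O[Si](C)(C)C(C)(C)C)cc1 | intermediate
23 | (3S,5E,7R)-3-(TBSO)-1,7-bis[4-(TBSO)phenyl]-7-[(triisopropylsilyloxy)ethynyl]hept-5-ene | CC(C)[Si](C(C)C)(C(C)C)OC#C[C@H](/C=C/C[C@@H](O[Si](C)(C)C(C)(C)C)CCc1ccc(O[Si](C)(C)C(C)(C)C)cc1)c1ccc(O[Si](C)(C)C(C)(C)C)cc1 | intermediate
24 | cyclobutane-1,3-dione | O=C1CC(=O)C1 | starting material
25 | 3-methoxycyclobut-2-en-1-one | COC1=CC(=O)C1 | intermediate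
26 | 3-methoxybuta-1,3-dien-1-one, the vinylketene (not isolated) | COC(=C)C=C=O | intermediate
27 | 4-(1-methoxyethenyl)-2-(R7)-3-(triisopropylsilyloxy)cyclobut-2-en-1-one, C4 unassigned (not isolated) | COC(=C)C1C(=O)C(=C1O[Si](C(C)C)(C(C)C)C(C)C)[C@H](/C=C/C[C@@H](O[Si](C)(C)C(C)(C)C)CCc1ccc(O[Si](C)(C)C(C)(C)C)cc1)c1ccc(O[Si](C)(C)C(C)(C)C)cc1 | intermediate
28 | (3E)-5-methoxy-2-(R7)-3-(triisopropylsilyloxy)hexa-1,3,5-trien-1-one, the dienylketene (not isolated) | C=C(OC)/C=C(/O[Si](C(C)C)(C(C)C)C(C)C)C(=C=O)[C@H](/C=C/C[C@@H](O[Si](C)(C)C(C)(C)C)CCc1ccc(O[Si](C)(C)C(C)(C)C)cc1)c1ccc(O[Si](C)(C)C(C)(C)C)cc1 | intermediate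
29 | 5-methoxy-2-(R7)-3-(triisopropylsilyloxy)cyclohexa-2,4-dien-1-one (not isolated) | COC1=CC(O[Si](C(C)C)(C(C)C)C(C)C)=C([C@H](/C=C/C[C@@H](O[Si](C)(C)C(C)(C)C)CCc2ccc(O[Si](C)(C)C(C)(C)C)cc2)c2ccc(O[Si](C)(C)C(C)(C)C)cc2)C(=O)C1 | intermediate
30 | 2-(R7)-5-methoxy-3-(triisopropylsilyloxy)phenol, (3S,7R) | COc1cc(O[Si](C(C)C)(C(C)C)C(C)C)c([C@H](/C=C/C[C@@H](O[Si](C)(C)C(C)(C)C)CCc2ccc(O[Si](C)(C)C(C)(C)C)cc2)c2ccc(O[Si](C)(C)C(C)(C)C)cc2)c(O)c1 | intermediate
31 | (3S,5E,7R)-7-[4-methoxy-2,6-bis(triisopropylsilyloxy)phenyl]-3-(TBSO)-1,7-bis[4-(TBSO)phenyl]hept-5-ene | COc1cc(O[Si](C(C)C)(C(C)C)C(C)C)c([C@H](/C=C/C[C@@H](O[Si](C)(C)C(C)(C)C)CCc2ccc(O[Si](C)(C)C(C)(C)C)cc2)c2ccc(O[Si](C)(C)C(C)(C)C)cc2)c(O[Si](C(C)C)(C(C)C)C(C)C)c1 | intermediate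
32 | (3S,5E,7R)-7-[3-iodo-4-methoxy-2,6-bis(triisopropylsilyloxy)phenyl]-3-(TBSO)-1,7-bis[4-(TBSO)phenyl]hept-5-ene | COc1cc(O[Si](C(C)C)(C(C)C)C(C)C)c([C@H](/C=C/C[C@@H](O[Si](C)(C)C(C)(C)C)CCc2ccc(O[Si](C)(C)C(C)(C)C)cc2)c2ccc(O[Si](C)(C)C(C)(C)C)cc2)c(O[Si](C(C)C)(C(C)C)C(C)C)c1I | intermediate
33 | 1-ethoxyethenyl arene, C1'–C(OEt)=CH2 on ring A of 31 (not isolated) | COc1cc(O[Si](C(C)C)(C(C)C)C(C)C)c([C@H](/C=C/C[C@@H](O[Si](C)(C)C(C)(C)C)CCc2ccc(O[Si](C)(C)C(C)(C)C)cc2)c2ccc(O[Si](C)(C)C(C)(C)C)cc2)c(O[Si](C(C)C)(C(C)C)C(C)C)c1C(=C)OCC | intermediate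
34 | 1-[3-(R7)-6-methoxy-2,4-bis(triisopropylsilyloxy)phenyl]ethan-1-one | COc1cc(O[Si](C(C)C)(C(C)C)C(C)C)c([C@H](/C=C/C[C@@H](O[Si](C)(C)C(C)(C)C)CCc2ccc(O[Si](C)(C)C(C)(C)C)cc2)c2ccc(O[Si](C)(C)C(C)(C)C)cc2)c(O[Si](C(C)C)(C(C)C)C(C)C)c1C(C)=O | intermediate
35 | lithium enolate of 34 (not isolated) | COc1cc(O[Si](C(C)C)(C(C)C)C(C)C)c([C@H](/C=C/C[C@@H](O[Si](C)(C)C(C)(C)C)CCc2ccc(O[Si](C)(C)C(C)(C)C)cc2)c2ccc(O[Si](C)(C)C(C)(C)C)cc2)c(O[Si](C(C)C)(C(C)C)C(C)C)c1C(=C)O[Li] | intermediate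
36 | lithium aldolate, β-carbinol carbon unassigned (not isolated) | COc1cc(O[Si](C(C)C)(C(C)C)C(C)C)c([C@H](/C=C/C[C@@H](O[Si](C)(C)C(C)(C)C)CCc2ccc(O[Si](C)(C)C(C)(C)C)cc2)c2ccc(O[Si](C)(C)C(C)(C)C)cc2)c(O[Si](C(C)C)(C(C)C)C(C)C)c1C(=O)CC(O[Li])c1ccc(O[Si](C)(C)C(C)(C)C)cc1 | intermediate
37 | β-mesyloxy ketone, β-carbon unassigned (not isolated) | COc1cc(O[Si](C(C)C)(C(C)C)C(C)C)c([C@H](/C=C/C[C@@H](O[Si](C)(C)C(C)(C)C)CCc2ccc(O[Si](C)(C)C(C)(C)C)cc2)c2ccc(O[Si](C)(C)C(C)(C)C)cc2)c(O[Si](C(C)C)(C(C)C)C(C)C)c1C(=O)CC(OS(C)(=O)=O)c1ccc(O[Si](C)(C)C(C)(C)C)cc1 | intermediate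
38 | (E)-1-[3-(R7)-6-methoxy-2,4-bis(triisopropylsilyloxy)phenyl]-3-[4-(tert-butyldimethylsilyloxy)phenyl]prop-2-en-1-one, the hexasilyl ether of epicalyxin B | COc1cc(O[Si](C(C)C)(C(C)C)C(C)C)c([C@H](/C=C/C[C@@H](O[Si](C)(C)C(C)(C)C)CCc2ccc(O[Si](C)(C)C(C)(C)C)cc2)c2ccc(O[Si](C)(C)C(C)(C)C)cc2)c(O[Si](C(C)C)(C(C)C)C(C)C)c1C(=O)/C=C/c1ccc(O[Si](C)(C)C(C)(C)C)cc1 | intermediate
39 | epicalyxin B, (3S,7R) | COc1cc(O)c([C@H](/C=C/C[C@@H](O)CCc2ccc(O)cc2)c2ccc(O)cc2)c(O)c1C(=O)/C=C/c1ccc(O)cc1 | target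

**Step count and risks**

Total step count: 21. Longest linear sequence: 18 steps (5 → 39 through steps 3–14 and 16–21).

Steps most likely to fail:

Step 16 (key step). The cyclobutenone is a vinylogous ester, so its ring opening may need temperatures at which the siloxyalkyne decomposes or at which the product phenol is acylated by the ketene. The fallback sets out from 23 and generates the same vinylketene 26 at room temperature by photochemical Wolff rearrangement, the diazo ketone variant of the benzannulation. Commercial 3,3-dimethoxybutan-2-one would lose methanol under acid catalysis to give 3-methoxybut-3-en-2-one F1. Trifluoroacetylation of its lithium enolate (LiHMDS, CF3CO2CH2CF3) would give 1,1,1-trifluoro-5-methoxyhex-5-ene-2,4-dione F2, and detrifluoroacetylative diazo transfer (MsN3, Et3N, H2O, MeCN) would give 1-diazo-3-methoxybut-3-en-2-one F3. Irradiation of F3 with 23 (Pyrex filter, toluene, rt) followed by warming to complete the ring opening and closure should come back to the route at 30.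

Step 12. Attack at C5 (which keeps the styrene conjugation) or ionisation of the electron-rich allylic phosphate before coupling would erode the regiocontrol and the transfer of chirality. The fallback sets out from 15 and replaces the copper substitution by a sigmatropic transfer. Reduction of 15 with NaAlH2(OCH2CH2OCH3)2 (THF, 0 °C) would give the (3S,5R,6E)-allylic alcohol F4. Johnson–Claisen rearrangement (CH3C(OEt)3, cat. propanoic acid, 130 °C) should pass through a chair transition state with suprafacial delivery and give ethyl 2-(R7)acetate F5 with the same C7 arrangement and an E C5=C6 bond. Two successive enolate brominations (LiHMDS then CBr4, −78 °C) would give ethyl 2,2-dibromo-2-(R7)acetate F6. Double bromine–lithium exchange (t-BuLi, THF, −78 → 0 °C) with loss of ethoxide would give the lithium ynolate 22, which is silylated as in step 14, so the route is rejoined at 23. This also bypasses the base-sensitive steps 13 and 14.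

Step 19. Transmetalation at the iodide flanked by OTIPS and OMe may be slow, so that protodeiodination outruns coupling. The fallback sets out from 32 and uses polar organometallic acylation. Iodine–magnesium exchange (i-PrMgCl·LiCl, THF, −20 °C, too weakly basic to touch C7–H) would give the arylmagnesium chloride F7. Acylation with N-methoxy-N-methylacetamide should give the methyl ketone and come back to the route at 34.

**Further compounds**

F1 | step 16 | 3-methoxybut-3-en-2-one | COC(=C)C(C)=O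
F2 | step 16 | 1,1,1-trifluoro-5-methoxyhex-5-ene-2,4-dione | COC(=C)C(=O)CC(=O)C(F)(F)F
F3 | step 16 | 1-diazo-3-methoxybut-3-en-2-one | COC(=C)C(=O)C=[N+]=[N-]
F4 | step 12 | (3S,5R,6E)-3-(TBSO)-1,7-bis[4-(TBSO)phenyl]hept-6-en-5-ol | O[C@@H](/C=C/c1ccc(O[Si](C)(C)C(C)(C)C)cc1)C[C@@H](O[Si](C)(C)C(C)(C)C)CCc1ccc(O[Si](C)(C)C(C)(C)C)cc1
F5 | step 12 | ethyl 2-(R7)acetate, (3S,5E,7R) | CCOC(=O)C[C@H](/C=C/C[C@@H](O[Si](C)(C)C(C)(C)C)CCc1ccc(O[Si](C)(C)C(C)(C)C)cc1)c1ccc(O[Si](C)(C)C(C)(C)C)cc1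
F6 | step 12 | ethyl 2,2-dibromo-2-(R7)acetate, (3S,5E,7R) | CCOC(=O)C(Br)(Br)[C@H](/C=C/C[C@@H](O[Si](C)(C)C(C)(C)C)CCc1ccc(O[Si](C)(C)C(C)(C)C)cc1)c1ccc(O[Si](C)(C)C(C)(C)C)cc1
F7 | step 19 | [3-(R7)-6-methoxy-2,4-bis(triisopropylsilyloxy)phenyl]magnesium chloride | COc1cc(O[Si](C(C)C)(C(C)C)C(C)C)c([C@H](/C=C/C[C@@H](O[Si](C)(C)C(C)(C)C)CCc2ccc(O[Si](C)(C)C(C)(C)C)cc2)c2ccc(O[Si](C)(C)C(C)(C)C)cc2)c(O[Si](C(C)C)(C(C)C)C(C)C)c1[Mg]Cl
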